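## Numbering and assumptions

- **Atom numbering, used for both halves:** C1 (CH bearing isopropyl), C2, C3, C4 (carbinol carbon), C5 and C6 (ring fusion), C7=C8 (enoate), C9 (OCH2), O10, C11 (lactone C=O), C12 (carboxyl), C13 (CH2O on C4). Primed numbers mark the half whose C12' is the free acid.
- **Compound names** carry systematic locants (cyclohexane-1-carboxylate or 2-benzoxepine numbering); the discussion uses C1–C13.
- **Assumption on the sense of induction:** the (S,S) ligand is taken to give 7 and the (R,R) ligand 20. If the sense is the reverse, the two ligands change places; nothing else changes, because both antipodes are needed.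
- **Assumption on 6:** it forms as a mixture of 2Z and 2E isomers that interconvert under the Lewis acid of step 3; the 2Z isomer is drawn.

## Analysis of the target

The target is an ester-linked dimer of two 1-oxo-octahydro-2-benzoxepine-4-carboxylic acids. In each half a cyclohexane (C1–C6) is trans-fused through C5–C6 to a seven-membered lactone (C5–C11(=O)–O10–C9–C8=C7–C6) that carries the C12 carboxyl on C8. Each half has four stereocentres: the isopropyl group on C1, the C7 arm on C6 and the C11 arm on C5 are all equatorial (C1/C6 trans, C5/C6 trans), and C4 is a tertiary carbinol with equatorial hydroxyl and axial CH2OH (C13). The halves are mirror images, (1R,4S,5S,6S) and (1'S,4'R,5'R,6'R); the molecule is chiral only because C12 of the first half is esterified with the C13' hydroxyl of the second while C13–OH and the C12' acid stay free. Both antipodes of one monomer are therefore needed, each unmasked differently. Each lactone is a 2-(acyloxymethyl)acrylate, so base can deconjugate it or open it by vinylogous elimination from C6–H; the C4 hydroxyl is β to C11 (retro-aldol, dehydration); and the free C13 hydroxyl of the first half sits cis to C11, where acid or base can move the lactone acyl group onto it to give a five-membered lactone. The hard points are the control of C4, the neutral handling of the late intermediates, and supplying two antipodal series without doubling the design work. The strategy rests on C5 lying between C4 and C11: with C4 taken back to a ketone, C4–C5–C11 is a β-keto ester and C5=C6 its alkylidene derivative, and a C3–C2 chain ending in a prenyl alkene can then deliver C1 together with its isopropyl group by an ene closure of C1–C6.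

## Retrosynthetic reasoning

**C4–O and C13–O of the first half (33 to 32).** The diol of the first half is taken back to the exocyclic alkene C4=C13 of 32. This hydroxy lactone array is the most fragile part of the target, so it is created last and under near-neutral conditions. The forward dihydroxylation has to choose the 1,1-disubstituted alkene over two enoates and the equatorial side of C4. Acid 32 comes from its tert-butyl ester 30 by a cleavage that uses no protic acid, because of the alkene.

**C12–O bond to C13' (30 to 19 and 28).** This is the only bond between the halves. Cutting it gives acid 19 and diol 28, which are antipodal at every shared centre and differ only in how C4/C13 and C12 are unmasked. The forward esterification must acylate the primary C13' hydroxyl of 28 beside its tertiary hydroxyl without deconjugating 19.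

**C4=C13 (17 to 16, 27 to 26).** Acid 19 comes from ester 17 by ester cleavage and diol 28 from alkene 27 by dihydroxylation; 17 and 27 are antipodes, so one sequence serves both series. The methylene carbon C13 is cut from the C4 ketone of 16 and 26. Keeping C4 as a ketone up to this point keeps C5 epimerisable, so the trans ring fusion is under thermodynamic control, and preserves the β-keto ester reactivity needed one step earlier. The forward reaction must olefinate a largely enolised ketone without base.

**The lactone ring (16 to 15 to 10 and 13).** C7=C8 is cut by ring-closing metathesis (16 to 15) and O10–C11 by ester exchange (15 to 10 and 13). Cutting the enoate alkene lets C8, C9 and C12 arrive together as the small achiral alcohol 13. Exchange at C11 is a privilege of β-keto esters and needs neither acid nor base. The forward metathesis must close a 1,1-disubstituted acrylate onto the C6 vinyl group.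

**C7 and the isopropyl group (10 to 9 to 8 to 7).** The vinyl group of 10 comes from aldehyde 9, this from alcohol 8, and 8 from benzyl ether 7 by a hydrogenation that also turns the isopropenyl group into isopropyl. These are oxidation-level changes on a fixed skeleton.

**C1–C6 (7 to 6), the key disconnection.** This bond joins two stereocentres, and cutting it converts ring and isopropenyl group into the acyclic, achiral alkylidene β-keto ester 6. The forward ene cyclisation gains the carbocycle and three stereocentres in one step, with every ring carbon at the right oxidation level (C4 ketone, C11 ester, C7 oxygenated). It has to select one face of C6 under a chiral Lewis acid and give the trans C1/C6 relationship; the antipodal series (20 to 28) starts from the same 6 with the mirror-image catalyst.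

**The precursor (6 to 4 and 5; 4 to 1 and 2; 13 to 11 and 12).** C5=C6 is cut by Knoevenagel condensation into β-keto ester 4 and aldehyde 5. C2–C3 of 4 is cut into 1 and 2 (dianion alkylation), and 13 into 11 and 12. All five starting materials are commodity chemicals.

## Alternatives that were turned down

**Alternative 1:** Oxepinone annulation. The cuts are O10–C9 and C7=C8, leading back to the trans aldehyde acid A2 (C7 aldehyde, C11 acid, C4/C13 diol as acetonide) and allyl 2-(diethoxyphosphoryl)acrylate A3. In the forward step a carbonate base lets the carboxylate of A2 add through O10 to the CH2 terminus of A3, and the phosphonate carbanion so formed at C8 olefinates the C7 aldehyde to give lactone A1.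
- For: two bonds and the ring in one operation, no transition metal, and an allyl ester can be carried because no metathesis follows, so the end game can be neutral.
- Against: A2 already contains the whole cyclohexane with all four stereocentres, so the harder half of the problem is left open. The base acts on a substrate whose C6–H is α to the aldehyde. A carboxylate is a weak, reversible Michael donor, and ring closure must outrun intermolecular olefination.
- Comparison: for the lactone alone this route is stronger (one step against ester exchange plus metathesis). The chosen strategy offers instead the carbocycle with three stereocentres in three steps from commodity chemicals, and then uses the β-keto ester it has made to attach the lactone arm. A separate synthesis of A2 would make the whole route longer.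

**Alternative 2:** Amine-catalysed triple cascade. The cuts are C6–C1, C2–C3 and C4=C5. 3-(4-Methoxybenzyloxy)propanal A5, (E)-3-methyl-1-nitrobut-1-ene A6 and acrolein A7 would combine under a diarylprolinol silyl ether (enamine addition, nitronate addition to the iminium ion, aldol condensation) to nitro cyclohexene carbaldehyde A4.
- For: three bonds, the ring and the C1/C6 pair in one step, by a reaction type that is established and usually highly enantioselective, with both catalyst antipodes available. On precedent for absolute control it is stronger than the chosen key step.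
- Against: A4 has its functionality in the wrong places. The nitro group on C2 must be removed. C5 is an sp2 CH without C11, so the lactone carbonyl carbon must be added by conjugate addition with control at C5 and then C4. The formyl group (C13) must be reduced and C4 hydroxylated. In addition A5 can lose its alkoxide under amine catalysis, and the branched A6 is a slow acceptor.
- Comparison: the cascade wins on known enantiocontrol but needs many corrective steps in each antipodal series. The chosen key step delivers every ring carbon at the oxidation level the target needs.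

**Alternative 3:** Carbonylative union. The cuts are C8–C12 and the C12–O bond to C13'. Alkenyl iodide A9 of one series, carbon monoxide A11 and the antipodal diol A10 would be joined by a zerovalent palladium catalyst to the protected dimer A8.
- For: the most convergent union, no activation of a sensitive unsaturated acid, and selective reaction at the primary hydroxyl. As a coupling it is as strong as or stronger than the esterification used here.
- Against: A9 and A10 do not come from a common intermediate, so the mirror-image economy of the target is lost. In A9 the C9–O10 bond is allylic to the C8–palladium bond, so β-acyloxy elimination or ionisation of the lactone can compete with carbonyl insertion. The allyl ester of A10 is itself a substrate for zerovalent palladium. The hindered alcohol A10 would have to be used near stoichiometrically. The monomer problem is left untouched.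
- Comparison: the chosen strategy offers one sequence that serves both antipodes up to 17 and 27, and a union whose chemoselectivity is predictable.

Key step: step 3

## Route

(S,S)-tBu-box is 2,2'-(propane-2,2-diyl)bis[(4S)-4-tert-butyl-4,5-dihydro-1,3-oxazole]; (R,R)-tBu-box is its antipode.

Step 1
Reactants: 1 methyl acetoacetate; 2 prenyl bromide (1-bromo-3-methylbut-2-ene)
Product: 4 methyl 7-methyl-3-oxooct-6-enoate, via acetoacetate dianion 3 (not isolated)
Conditions: NaH, THF, 0 °C; n-BuLi, 0 °C; then 2, 0 °C → rt; aq. HCl
Reagents that add atoms: none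
Why: γ-Alkylation of an acetoacetate dianion: the second deprotonation creates the more reactive terminal carbanion, which displaces bromide from the allylic halide by SN2 and forms C2–C3; no stereocentre is involved.

Step 2
Reactants: 4 methyl 7-methyl-3-oxooct-6-enoate; 5 benzyloxyacetaldehyde
Product: 6 methyl (2Z)-2-[2-(benzyloxy)ethylidene]-7-methyl-3-oxooct-6-enoate (obtained together with its 2E isomer)
Conditions: piperidine (cat.), AcOH (cat.), 4 Å MS, CH2Cl2, 0 °C → rt
Reagents that add atoms: none
Why: Knoevenagel condensation through the iminium ion of 5 forms C5=C6, the water going to the sieves. The double-bond geometry does not matter because the isomers equilibrate in step 3, and mild catalysis at low temperature avoids migration of the double bond toward the benzyloxy carbon.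

Step 3
Reactants: 6 methyl (2Z)-2-[2-(benzyloxy)ethylidene]-7-methyl-3-oxooct-6-enoate (2Z/2E mixture)
Product: 7 methyl (1S,2R,3S)-2-[(benzyloxy)methyl]-6-oxo-3-(prop-1-en-2-yl)cyclohexane-1-carboxylate
Conditions: Cu(OTf)2 (10 mol%), (S,S)-tBu-box (11 mol%), 4 Å MS, CH2Cl2, −20 °C → rt
Reagents that add atoms: none
Why: Proposed new method: divalent copper binds both carbonyl oxygens of 6, which makes C6 strongly electrophilic and lets the 2Z and 2E isomers interconvert; the prenyl alkene attacks C6 through C1, the Markovnikov end, and a methyl hydrogen of the developing tertiary cation then passes to C5 of the copper enolate, so that the net change is an intramolecular ene reaction forming C1–C6 and leaving an isopropenyl group on C1. The closest known reaction types are the Lewis-acid ene cyclisation of alkylidene 1,3-dicarbonyl compounds onto trisubstituted alkenes (domino Knoevenagel–ene sequence) and the copper bis(oxazoline) catalysed addition of π-nucleophiles to chelated alkylidene malonates; their combination on a β-keto ester whose tether leaves from the ketone carbon is untested. The cyclohexanone ring closes in the 6-endo-trig mode with respect to the C5=C6 acceptor, C4, C5 and C6 all becoming ring atoms. Because the hydrogen has to reach C5 across the ring, the bond-forming half-chair should hold the prenyl terminus axial on C1 and, to escape allylic strain with the planar chelate, the benzyloxymethyl group axial on C6, that is anti to each other, so that C1 and C6 emerge trans and the ring then flips to the all-equatorial chair. The absolute configuration of C6, and through the half-chair that of C1, is decided by the ligand, whose tert-butyl groups leave one face of the chelate plane open to the tether. C5 is not fixed here: as the α-carbon of a β-keto ester it settles by enolisation into the isomer with the ester equatorial and trans to C6. The step needs hydrogen transfer to win over capture of the cation by oxygen or by an external nucleophile, which is secured by the geometry (an ester oxygen could only close a bridged ring with a bridgehead double bond) and by the weakly nucleophilic triflate.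

Step 4
Reactants: 7 methyl (1S,2R,3S)-2-[(benzyloxy)methyl]-6-oxo-3-(prop-1-en-2-yl)cyclohexane-1-carboxylate
Product: 8 methyl (1S,2R,3R)-2-(hydroxymethyl)-6-oxo-3-(propan-2-yl)cyclohexane-1-carboxylate
Conditions: H2 (1 atm), Pd(OH)2/C, EtOAc/EtOH, rt
Reagents that add atoms: none
Why: Heterogeneous hydrogenation saturates the 1,1-disubstituted alkene and hydrogenolyses the benzyl ether in one operation, while the ketone and its chelated enol are left alone. No stereocentre is formed or touched; the descriptor at C3 changes only because the substituent priorities change.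

Step 5
Reactants: 8 methyl (1S,2R,3R)-2-(hydroxymethyl)-6-oxo-3-(propan-2-yl)cyclohexane-1-carboxylate
Product: 9 methyl (1S,2R,3R)-2-formyl-6-oxo-3-(propan-2-yl)cyclohexane-1-carboxylate
Conditions: Pr4N[RuO4] (5 mol%), NMO, 4 Å MS, CH2Cl2, 0 °C → rt
Reagents that add atoms: none
Why: Ley–Griffith oxidation of the primary alcohol stops at the aldehyde under neutral, anhydrous conditions, which keeps C6 (now α to the aldehyde) from epimerising and leaves the β-keto ester untouched.

Step 6
Reactants: 9 methyl (1S,2R,3R)-2-formyl-6-oxo-3-(propan-2-yl)cyclohexane-1-carboxylate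
Product: 10 methyl (1S,2R,3R)-2-ethenyl-6-oxo-3-(propan-2-yl)cyclohexane-1-carboxylate
Conditions: Ph3PCH3Br (2.6 equiv), KN(SiMe3)2 (2.5 equiv), THF, 0 °C; then 9, −78 → 0 °C; aq. NH4Cl
Reagents that add atoms: methyltriphenylphosphonium bromide, C[P+](c1ccccc1)(c1ccccc1)c1ccccc1.[Br-]
Why: Wittig methylenation: the first equivalent of ylide deprotonates the β-keto ester, whose enolate shields the C4 ketone, and the excess ylide converts the aldehyde into the C6 vinyl group. The monoanion resists a second deprotonation at C6, so the C6 configuration should survive at low temperature.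

Step 7
Reactants: 11 tert-butyl acrylate; 12 formaldehyde (37% aqueous solution)
Product: 13 tert-butyl 2-(hydroxymethyl)prop-2-enoate
Conditions: DABCO, 1,4-dioxane/H2O, rt
Reagents that add atoms: none
Why: Morita–Baylis–Hillman reaction: DABCO adds to the acrylate and the resulting enolate is hydroxymethylated by formaldehyde, giving the C8/C9/C12 unit with its alcohol and its 1,1-disubstituted alkene.

Step 8
Reactants: 10 methyl (1S,2R,3R)-2-ethenyl-6-oxo-3-(propan-2-yl)cyclohexane-1-carboxylate; 13 tert-butyl 2-(hydroxymethyl)prop-2-enoate
Product: 15 2-(tert-butoxycarbonyl)prop-2-en-1-yl (1S,2R,3R)-2-ethenyl-6-oxo-3-(propan-2-yl)cyclohexane-1-carboxylate, via acylketene 14 (not isolated)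
Conditions: 13 (1.5 equiv), BHT (cat.), toluene, reflux, 4 Å MS in a Soxhlet thimble
Reagents that add atoms: none
Why: Thermal ester exchange peculiar to β-keto esters: loss of methanol from the enol gives acylketene 14, which the primary alcohol 13 captures at C11. No amine is used, so the allylic ester formed is not ionised, and C5 returns by enolisation to the trans (equatorial) isomer.

Step 9
Reactants: 15 2-(tert-butoxycarbonyl)prop-2-en-1-yl (1S,2R,3R)-2-ethenyl-6-oxo-3-(propan-2-yl)cyclohexane-1-carboxylate
Product: 16 tert-butyl (5aS,6R,9aS)-1,9-dioxo-6-(propan-2-yl)-1,3,5a,6,7,8,9,9a-octahydro-2-benzoxepine-4-carboxylate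
Conditions: second-generation Hoveyda–Grubbs catalyst RuCl2(H2IMes)(=CH-C6H4-2-OiPr) (5–10 mol%), toluene (0.002 M), 80 °C, argon sparge
Reagents that add atoms: none
Why: Ring-closing metathesis: the catalyst loads on the monosubstituted C6 vinyl group and closes onto the 1,1-disubstituted acrylate, forming C7=C8 and the seven-membered lactone with loss of ethene. The ring enforces the alkene geometry, and the trans-diequatorial arms on C5 and C6 are well placed for a trans-fused ring.

Step 10
Reactants: 16 tert-butyl (5aS,6R,9aS)-1,9-dioxo-6-(propan-2-yl)-1,3,5a,6,7,8,9,9a-octahydro-2-benzoxepine-4-carboxylate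
Product: 17 tert-butyl (5aS,6R,9aS)-9-methylidene-1-oxo-6-(propan-2-yl)-1,3,5a,6,7,8,9,9a-octahydro-2-benzoxepine-4-carboxylate
Conditions: Zn, CH2Br2, TiCl4, THF (reagent aged at 5 °C); then 16, CH2Cl2, 0 °C → rt
Reagents that add atoms: dibromomethane, BrCBr
Why: Takai–Lombardo methylenation with the zinc/titanium methylene reagent, which is not basic, so the largely enolised β-keto lactone is olefinated and not merely deprotonated, and a ketone reacts far faster than an ester or lactone. C5 is carried over from the keto tautomer that reacts (trans ring fusion) and is no longer epimerisable afterwards.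

Step 11
Reactants: 17 tert-butyl (5aS,6R,9aS)-9-methylidene-1-oxo-6-(propan-2-yl)-1,3,5a,6,7,8,9,9a-octahydro-2-benzoxepine-4-carboxylate
Product: 19 (5aS,6R,9aS)-9-methylidene-1-oxo-6-(propan-2-yl)-1,3,5a,6,7,8,9,9a-octahydro-2-benzoxepine-4-carboxylic acid, via trimethylsilyl ester 18 (not isolated)
Conditions: TMSOTf, 2,6-lutidine, CH2Cl2, 0 °C → rt; then pH 4 aqueous citrate
Reagents that add atoms: none
Why: Cleavage of the tert-butyl ester by a silyl triflate and a hindered pyridine: O-silylation of the ester carbonyl is followed by loss of 2-methylpropene, and silyl ester 18 hydrolyses on work-up. No protic acid is present, which spares the exocyclic alkene and the C5 stereocentre.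

Step 12
Reactants: 6 methyl (2Z)-2-[2-(benzyloxy)ethylidene]-7-methyl-3-oxooct-6-enoate (2Z/2E mixture)
Product: 20 methyl (1R,2S,3R)-2-[(benzyloxy)methyl]-6-oxo-3-(prop-1-en-2-yl)cyclohexane-1-carboxylate (antipode of 7)
Conditions: Cu(OTf)2 (10 mol%), (R,R)-tBu-box (11 mol%), 4 Å MS, CH2Cl2, −20 °C → rt
Reagents that add atoms: none
Why: Proposed new method: the same copper-chelate ene cyclisation as in step 3 (attack of C1 on the chelated C6, then hydrogen transfer from a methyl group to C5), run with the mirror-image ligand; the achiral substrate then passes through the mirror-image half-chair and gives 20 with C1/C6 trans and C5 under thermodynamic control. The closest known reaction types are again the Lewis-acid ene cyclisation of alkylidene 1,3-dicarbonyl compounds and the copper bis(oxazoline) activation of alkylidene malonates.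

Step 13
Reactants: 20 methyl (1R,2S,3R)-2-[(benzyloxy)methyl]-6-oxo-3-(prop-1-en-2-yl)cyclohexane-1-carboxylate
Product: 21 methyl (1R,2S,3S)-2-(hydroxymethyl)-6-oxo-3-(propan-2-yl)cyclohexane-1-carboxylate
Conditions: H2 (1 atm), Pd(OH)2/C, EtOAc/EtOH, rt
Reagents that add atoms: none
Why: Hydrogenation of the isopropenyl group and hydrogenolysis of the benzyl ether, as in step 4; no stereocentre is touched.

Step 14
Reactants: 21 methyl (1R,2S,3S)-2-(hydroxymethyl)-6-oxo-3-(propan-2-yl)cyclohexane-1-carboxylate
Product: 22 methyl (1R,2S,3S)-2-formyl-6-oxo-3-(propan-2-yl)cyclohexane-1-carboxylate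
Conditions: Pr4N[RuO4] (5 mol%), NMO, 4 Å MS, CH2Cl2, 0 °C → rt
Reagents that add atoms: none
Why: Ley–Griffith oxidation to the aldehyde under neutral conditions, as in step 5; C6 is not epimerised.

Step 15
Reactants: 22 methyl (1R,2S,3S)-2-formyl-6-oxo-3-(propan-2-yl)cyclohexane-1-carboxylate
Product: 23 methyl (1R,2S,3S)-2-ethenyl-6-oxo-3-(propan-2-yl)cyclohexane-1-carboxylate
Conditions: Ph3PCH3Br (2.6 equiv), KN(SiMe3)2 (2.5 equiv), THF, 0 °C; then 22, −78 → 0 °C; aq. NH4Cl
Reagents that add atoms: methyltriphenylphosphonium bromide, C[P+](c1ccccc1)(c1ccccc1)c1ccccc1.[Br-]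
Why: Wittig methylenation of the aldehyde with the β-keto ester masked as its enolate, as in step 6.

Step 16
Reactants: 23 methyl (1R,2S,3S)-2-ethenyl-6-oxo-3-(propan-2-yl)cyclohexane-1-carboxylate; 13 tert-butyl 2-(hydroxymethyl)prop-2-enoate
Product: 25 2-(tert-butoxycarbonyl)prop-2-en-1-yl (1R,2S,3S)-2-ethenyl-6-oxo-3-(propan-2-yl)cyclohexane-1-carboxylate, via acylketene 24 (not isolated)
Conditions: 13 (1.5 equiv), BHT (cat.), toluene, reflux, 4 Å MS in a Soxhlet thimble
Reagents that add atoms: none
Why: Thermal β-keto ester exchange through acylketene 24, as in step 8; C5 returns to the trans isomer.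

Step 17
Reactants: 25 2-(tert-butoxycarbonyl)prop-2-en-1-yl (1R,2S,3S)-2-ethenyl-6-oxo-3-(propan-2-yl)cyclohexane-1-carboxylate
Product: 26 tert-butyl (5aR,6S,9aR)-1,9-dioxo-6-(propan-2-yl)-1,3,5a,6,7,8,9,9a-octahydro-2-benzoxepine-4-carboxylate
Conditions: second-generation Hoveyda–Grubbs catalyst RuCl2(H2IMes)(=CH-C6H4-2-OiPr) (5–10 mol%), toluene (0.002 M), 80 °C, argon sparge
Reagents that add atoms: none
Why: Ring-closing metathesis forming C7'=C8' and the seven-membered lactone, as in step 9.

Step 18
Reactants: 26 tert-butyl (5aR,6S,9aR)-1,9-dioxo-6-(propan-2-yl)-1,3,5a,6,7,8,9,9a-octahydro-2-benzoxepine-4-carboxylate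
Product: 27 tert-butyl (5aR,6S,9aR)-9-methylidene-1-oxo-6-(propan-2-yl)-1,3,5a,6,7,8,9,9a-octahydro-2-benzoxepine-4-carboxylate
Conditions: Zn, CH2Br2, TiCl4, THF (reagent aged at 5 °C); then 26, CH2Cl2, 0 °C → rt
Reagents that add atoms: dibromomethane, BrCBr
Why: Takai–Lombardo methylenation of the C4' ketone under non-basic conditions, as in step 10; C5' keeps the trans ring fusion.

Step 19
Reactants: 27 tert-butyl (5aR,6S,9aR)-9-methylidene-1-oxo-6-(propan-2-yl)-1,3,5a,6,7,8,9,9a-octahydro-2-benzoxepine-4-carboxylate
Product: 28 tert-butyl (5aR,6S,9R,9aR)-9-hydroxy-9-(hydroxymethyl)-1-oxo-6-(propan-2-yl)-1,3,5a,6,7,8,9,9a-octahydro-2-benzoxepine-4-carboxylate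
Conditions: OsO4 (2 mol%), NMO, acetone/H2O, 0 °C; aq. NaHSO3
Reagents that add atoms: osmium tetroxide, O=[Os](=O)(=O)=O; N-methylmorpholine N-oxide, C[N+]1([O-])CCOCC1; water, O
Why: Catalytic osmium tetroxide dihydroxylation with NMO as co-oxidant; the electron-rich 1,1-disubstituted alkene reacts in preference to the trisubstituted enoate. C4' is set by approach of the bulky reagent from the equatorial side of the chair (the axial side is screened by the axial hydrogens on C2' and C6'), which places the hydroxyl equatorial and C13' axial.

Step 20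
Reactants: 19 (5aS,6R,9aS)-9-methylidene-1-oxo-6-(propan-2-yl)-1,3,5a,6,7,8,9,9a-octahydro-2-benzoxepine-4-carboxylic acid; 28 tert-butyl (5aR,6S,9R,9aR)-9-hydroxy-9-(hydroxymethyl)-1-oxo-6-(propan-2-yl)-1,3,5a,6,7,8,9,9a-octahydro-2-benzoxepine-4-carboxylate
Product: 30 [(5aR,6S,9R,9aR)-4-(tert-butoxycarbonyl)-9-hydroxy-1-oxo-6-(propan-2-yl)-1,3,5a,6,7,8,9,9a-octahydro-2-benzoxepin-9-yl]methyl (5aS,6R,9aS)-9-methylidene-1-oxo-6-(propan-2-yl)-1,3,5a,6,7,8,9,9a-octahydro-2-benzoxepine-4-carboxylate, via mixed anhydride 29 (not isolated)
Conditions: 2,4,6-Cl3C6H2COCl, Et3N, THF, 0 °C; then 28, DMAP, toluene, 0 °C → rt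
Reagents that add atoms: none
Why: Yamaguchi esterification: mixed anhydride 29 passes the acyl group of 19 through the acylpyridinium ion to the primary C13' hydroxyl of 28, and the tertiary C4' hydroxyl does not compete. Low temperature and the minimum of amine limit γ-deprotonation of the activated enoate.

Step 21
Reactants: 30 tert-butyl ester of the coupled dimer (named in step 20)
Product: 32 (5aR,6S,9R,9aR)-9-hydroxy-9-({[(5aS,6R,9aS)-9-methylidene-1-oxo-6-(propan-2-yl)-1,3,5a,6,7,8,9,9a-octahydro-2-benzoxepine-4-carbonyl]oxy}methyl)-1-oxo-6-(propan-2-yl)-1,3,5a,6,7,8,9,9a-octahydro-2-benzoxepine-4-carboxylic acid, via bis(trimethylsilyl) derivative 31 (not isolated)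
Conditions: TMSOTf, 2,6-lutidine, CH2Cl2, 0 °C → rt; then aq. citric acid/THF
Reagents that add atoms: none
Why: The same silyl triflate cleavage of the tert-butyl ester as in step 11; the tertiary hydroxyl is silylated in passing and both silyl groups of 31 are lost on the mildly acidic work-up. That work-up is harmless here because the intermediate has no free C13 hydroxyl beside a lactone.

Step 22
Reactants: 32 methylene dimer acid (named in step 21)
Product: 33 CNP0340505.1, (5aR,6S,9R,9aR)-9-hydroxy-9-({[(5aS,6R,9S,9aS)-9-hydroxy-9-(hydroxymethyl)-1-oxo-6-(propan-2-yl)-1,3,5a,6,7,8,9,9a-octahydro-2-benzoxepine-4-carbonyl]oxy}methyl)-1-oxo-6-(propan-2-yl)-1,3,5a,6,7,8,9,9a-octahydro-2-benzoxepine-4-carboxylic acid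
Conditions: OsO4 (2 mol%), NMO, acetone/H2O, 0 °C; aq. NaHSO3; adjust to pH 4
Reagents that add atoms: osmium tetroxide, O=[Os](=O)(=O)=O; N-methylmorpholine N-oxide, C[N+]1([O-])CCOCC1; water, O
Why: Catalytic osmium tetroxide dihydroxylation as in step 19, now on the first half: the only electron-rich alkene is C4=C13, and equatorial approach should set C4 as S with equatorial hydroxyl and axial CH2OH. The sensitive hydroxy lactone array is thus formed last and under near-neutral conditions.

## Compound list

1 | methyl acetoacetate | COC(=O)CC(C)=O | starting material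
2 | prenyl bromide (1-bromo-3-methylbut-2-ene) | CC(C)=CCBr | starting material
3 | dianion of methyl acetoacetate (sodium lithium salt) | [Li+].[Na+].[CH2-]C(=O)[CH-]C(=O)OC | intermediate (not isolated)
4 | methyl 7-methyl-3-oxooct-6-enoate | COC(=O)CC(=O)CCC=C(C)C | intermediate
5 | benzyloxyacetaldehyde | O=CCOCc1ccccc1 | starting material
6 | methyl (2Z)-2-[2-(benzyloxy)ethylidene]-7-methyl-3-oxooct-6-enoate (used with its 2E isomer) | COC(=O)/C(C(=O)CCC=C(C)C)=C\COCc1ccccc1 | intermediate
7 | methyl (1S,2R,3S)-2-[(benzyloxy)methyl]-6-oxo-3-(prop-1-en-2-yl)cyclohexane-1-carboxylate | CC(=C)[C@H]1CCC(=O)[C@@H](C(=O)OC)[C@@H]1COCc1ccccc1 | intermediate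
8 | methyl (1S,2R,3R)-2-(hydroxymethyl)-6-oxo-3-(propan-2-yl)cyclohexane-1-carboxylate | CC(C)[C@H]1CCC(=O)[C@@H](C(=O)OC)[C@@H]1CO | intermediate
9 | methyl (1S,2R,3R)-2-formyl-6-oxo-3-(propan-2-yl)cyclohexane-1-carboxylate | CC(C)[C@H]1CCC(=O)[C@@H](C(=O)OC)[C@@H]1C=O | intermediate
10 | methyl (1S,2R,3R)-2-ethenyl-6-oxo-3-(propan-2-yl)cyclohexane-1-carboxylate | CC(C)[C@H]1CCC(=O)[C@@H](C(=O)OC)[C@@H]1C=C | intermediate
11 | tert-butyl acrylate | C=CC(=O)OC(C)(C)C | starting material
12 | formaldehyde | C=O | starting material
13 | tert-butyl 2-(hydroxymethyl)prop-2-enoate | C=C(CO)C(=O)OC(C)(C)C | intermediate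
14 | (3R,4R)-3-ethenyl-2-(oxomethylidene)-4-(propan-2-yl)cyclohexan-1-one (acylketene) | CC(C)[C@H]1CCC(=O)C(=C=O)[C@@H]1C=C | intermediate (not isolated)
15 | 2-(tert-butoxycarbonyl)prop-2-en-1-yl (1S,2R,3R)-2-ethenyl-6-oxo-3-(propan-2-yl)cyclohexane-1-carboxylate | CC(C)[C@H]1CCC(=O)[C@@H](C(=O)OCC(=C)C(=O)OC(C)(C)C)[C@@H]1C=C | intermediate
16 | tert-butyl (5aS,6R,9aS)-1,9-dioxo-6-(propan-2-yl)-1,3,5a,6,7,8,9,9a-octahydro-2-benzoxepine-4-carboxylate | CC(C)[C@H]1CCC(=O)[C@H]2C(=O)OCC(C(=O)OC(C)(C)C)=C[C@H]12 | intermediate
17 | tert-butyl (5aS,6R,9aS)-9-methylidene-1-oxo-6-(propan-2-yl)-1,3,5a,6,7,8,9,9a-octahydro-2-benzoxepine-4-carboxylate | CC(C)[C@H]1CCC(=C)[C@H]2C(=O)OCC(C(=O)OC(C)(C)C)=C[C@H]12 | intermediate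
18 | trimethylsilyl (5aS,6R,9aS)-9-methylidene-1-oxo-6-(propan-2-yl)-1,3,5a,6,7,8,9,9a-octahydro-2-benzoxepine-4-carboxylate | CC(C)[C@H]1CCC(=C)[C@H]2C(=O)OCC(C(=O)O[Si](C)(C)C)=C[C@H]12 | intermediate (not isolated)
19 | (5aS,6R,9aS)-9-methylidene-1-oxo-6-(propan-2-yl)-1,3,5a,6,7,8,9,9a-octahydro-2-benzoxepine-4-carboxylic acid | CC(C)[C@H]1CCC(=C)[C@H]2C(=O)OCC(C(=O)O)=C[C@H]12 | intermediate
20 | methyl (1R,2S,3R)-2-[(benzyloxy)methyl]-6-oxo-3-(prop-1-en-2-yl)cyclohexane-1-carboxylate | CC(=C)[C@@H]1CCC(=O)[C@H](C(=O)OC)[C@H]1COCc1ccccc1 | intermediate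
21 | methyl (1R,2S,3S)-2-(hydroxymethyl)-6-oxo-3-(propan-2-yl)cyclohexane-1-carboxylate | CC(C)[C@@H]1CCC(=O)[C@H](C(=O)OC)[C@H]1CO | intermediate
22 | methyl (1R,2S,3S)-2-formyl-6-oxo-3-(propan-2-yl)cyclohexane-1-carboxylate | CC(C)[C@@H]1CCC(=O)[C@H](C(=O)OC)[C@H]1C=O | intermediate
23 | methyl (1R,2S,3S)-2-ethenyl-6-oxo-3-(propan-2-yl)cyclohexane-1-carboxylate | CC(C)[C@@H]1CCC(=O)[C@H](C(=O)OC)[C@H]1C=C | intermediate
24 | (3S,4S)-3-ethenyl-2-(oxomethylidene)-4-(propan-2-yl)cyclohexan-1-one (acylketene) | CC(C)[C@@H]1CCC(=O)C(=C=O)[C@H]1C=C | intermediate (not isolated)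
25 | 2-(tert-butoxycarbonyl)prop-2-en-1-yl (1R,2S,3S)-2-ethenyl-6-oxo-3-(propan-2-yl)cyclohexane-1-carboxylate | CC(C)[C@@H]1CCC(=O)[C@H](C(=O)OCC(=C)C(=O)OC(C)(C)C)[C@H]1C=C | intermediate
26 | tert-butyl (5aR,6S,9aR)-1,9-dioxo-6-(propan-2-yl)-1,3,5a,6,7,8,9,9a-octahydro-2-benzoxepine-4-carboxylate | CC(C)[C@@H]1CCC(=O)[C@@H]2C(=O)OCC(C(=O)OC(C)(C)C)=C[C@@H]12 | intermediate
27 | tert-butyl (5aR,6S,9aR)-9-methylidene-1-oxo-6-(propan-2-yl)-1,3,5a,6,7,8,9,9a-octahydro-2-benzoxepine-4-carboxylate | CC(C)[C@@H]1CCC(=C)[C@@H]2C(=O)OCC(C(=O)OC(C)(C)C)=C[C@@H]12 | intermediate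
28 | tert-butyl (5aR,6S,9R,9aR)-9-hydroxy-9-(hydroxymethyl)-1-oxo-6-(propan-2-yl)-1,3,5a,6,7,8,9,9a-octahydro-2-benzoxepine-4-carboxylate | CC(C)[C@@H]1CC[C@](O)(CO)[C@@H]2C(=O)OCC(C(=O)OC(C)(C)C)=C[C@@H]12 | intermediate
29 | mixed anhydride of 19 with 2,4,6-trichlorobenzoic acid | CC(C)[C@H]1CCC(=C)[C@H]2C(=O)OCC(C(=O)OC(=O)c3c(Cl)cc(Cl)cc3Cl)=C[C@H]12 | intermediate (not isolated)
30 | [(5aR,6S,9R,9aR)-4-(tert-butoxycarbonyl)-9-hydroxy-1-oxo-6-(propan-2-yl)-1,3,5a,6,7,8,9,9a-octahydro-2-benzoxepin-9-yl]methyl (5aS,6R,9aS)-9-methylidene-1-oxo-6-(propan-2-yl)-1,3,5a,6,7,8,9,9a-octahydro-2-benzoxepine-4-carboxylate | CC(C)[C@H]1CCC(=C)[C@H]2C(=O)OCC(C(=O)OC[C@@]3(O)CC[C@@H](C(C)C)[C@@H]4C=C(C(=O)OC(C)(C)C)COC(=O)[C@H]43)=C[C@H]12 | intermediate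
31 | trimethylsilyl ester and C4' trimethylsilyl ether of 32 | CC(C)[C@H]1CCC(=C)[C@H]2C(=O)OCC(C(=O)OC[C@@]3(O[Si](C)(C)C)CC[C@@H](C(C)C)[C@@H]4C=C(C(=O)O[Si](C)(C)C)COC(=O)[C@H]43)=C[C@H]12 | intermediate (not isolated)
32 | (5aR,6S,9R,9aR)-9-hydroxy-9-({[(5aS,6R,9aS)-9-methylidene-1-oxo-6-(propan-2-yl)-1,3,5a,6,7,8,9,9a-octahydro-2-benzoxepine-4-carbonyl]oxy}methyl)-1-oxo-6-(propan-2-yl)-1,3,5a,6,7,8,9,9a-octahydro-2-benzoxepine-4-carboxylic acid | CC(C)[C@H]1CCC(=C)[C@H]2C(=O)OCC(C(=O)OC[C@@]3(O)CC[C@@H](C(C)C)[C@@H]4C=C(C(=O)O)COC(=O)[C@H]43)=C[C@H]12 | intermediate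
33 | CNP0340505.1, (5aR,6S,9R,9aR)-9-hydroxy-9-({[(5aS,6R,9S,9aS)-9-hydroxy-9-(hydroxymethyl)-1-oxo-6-(propan-2-yl)-1,3,5a,6,7,8,9,9a-octahydro-2-benzoxepine-4-carbonyl]oxy}methyl)-1-oxo-6-(propan-2-yl)-1,3,5a,6,7,8,9,9a-octahydro-2-benzoxepine-4-carboxylic acid | CC(C)[C@H]1CC[C@@](O)(CO)[C@H]2C(=O)OCC(C(=O)OC[C@@]3(O)CC[C@@H](C(C)C)[C@@H]4C=C(C(=O)O)COC(=O)[C@H]43)=C[C@H]12 | target

## Step count and least certain steps

Total: 22 steps. Longest linear sequence: 13 steps (1, 2, 3, 4, 5, 6, 8, 9, 10, 11, 20, 21, 22; the branch through steps 12 to 19 is equally long).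

**Steps 3 and 12 (key step, the two steps that carry the new-method label).**
- What may go wrong: weak discrimination between the two faces of the chelate, because C6 lies far from the ligand substituents. The product can bind copper as a β-keto ester enolate and set TfOH free, so that a racemic acid-driven cyclisation takes over. Bond formation through the half-chair with the C6 side chain equatorial would give the cis C1/C6 isomer, and proton loss from C1 in place of hydrogen transfer would give the isopropylidene isomer.
- Fallback (known chemistry), setting out from 6: cyclisation with FeCl3 on Al2O3 in CH2Cl2 (−78 °C → rt), the achiral Lewis-acid ene protocol for alkylidene 1,3-dicarbonyl compounds, gives the racemic keto ester F1 (equal parts of 7 and 20). F1 carries a benzyl chromophore and is resolved by preparative chromatography on an amylose carbamate chiral phase. The antipodes are assigned (for example by anomalous-dispersion X-ray analysis of a heavy-atom ester made from 8 or 21) and come back to the route as 7 (before step 4) and 20 (before step 13). The target consumes both antipodes in equal amounts, so the resolution wastes nothing. For step 12 the same fallback applies and makes no further compound (F0).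

**Steps 10 and 18 (methylenation of the β-keto lactone).**
- What may go wrong: the ketone is largely present as a chelated enol, so metalation of the enol may consume the reagent and return starting material; prolonged contact with the titanium and zinc halides may also cleave the tert-butyl ester.
- Fallback, setting out from 16: the enol triflate F2 (Tf2O, iPr2NEt, CH2Cl2, −78 °C) is coupled with Me3SiCH2MgCl under Pd(PPh3)4 (zerovalent palladium; Kumada coupling) to the allylsilane F3. Protodesilylation (Bu4NF buffered with AcOH, THF, 0 °C) protonates the dienolate at C5 and moves the double bond to C4=C13, coming back to the route at 17; the C5 configuration then rests on kinetic protonation and has to be checked. The mirror-image sequence from 26 through the enol triflate F4 and the allylsilane F5 comes back at 27.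

**Steps 9 and 17 (ring-closing metathesis).**
- What may go wrong: intermolecular metathesis through the vinyl group may outrun ring closure, because the ester prefers the extended rotamer and the electron-poor 1,1-disubstituted alkene is a slow partner; the β-dicarbonyl unit may also tie up the catalyst.
- Fallback, setting out from 10: the order of bond formation is reversed. Cross-metathesis of 10 with an excess of 13 (same ruthenium catalyst, expected to give the E enoate) leads to the hydroxy enoate F6. Heating F6 in toluene lets the C9 hydroxyl capture the acylketene within the molecule and closes the lactone, coming back at 16. The mirror-image sequence from 23 through the hydroxy enoate F7 comes back at 26.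

**Steps 19 and 22 (dihydroxylation).**
- What may go wrong: too small a preference for the equatorial side of the exocyclic alkene, giving the C4 epimer; in step 22 also migration of the lactone acyl group to the new C13 hydroxyl during work-up.
- Fallback, setting out from 27 (to 28) and from 32 (to 33): reagent control in place of substrate control. The osmylation is run with OsO4 bound to a cinchona ligand, (DHQD)2PHAL for one antipodal environment and (DHQ)2PHAL for the other, in the stoichiometric, non-basic format (toluene/CH2Cl2, −78 °C, then NaHSO3). No compound outside the list is made (F0).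

**Step 20 (esterification).**
- What may go wrong: after activation of 19, deprotonation at the γ-position (C6–H) may deconjugate the enoate or open the lactone through a vinylketene; the neopentyl-type C13' hydroxyl is slow, so acyl migration within 28 can compete.
- Fallback, setting out from 28: the ester is made by alkylating the carboxylate. 28 is cyclodehydrated under Mitsunobu conditions (PPh3, DIAD; the primary hydroxyl is activated, C4' keeps its configuration) to the spiro-epoxide F8. The caesium salt of 19 (Cs2CO3, DMF, 50 °C) opens F8 at the primary carbon C13' and comes back to the route at 30.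

## Further compounds

F1 | step 3 | racemic keto ester (equal parts of 7 and 20) | CC(=C)[C@H]1CCC(=O)[C@@H](C(=O)OC)[C@@H]1COCc1ccccc1.CC(=C)[C@@H]1CCC(=O)[C@H](C(=O)OC)[C@H]1COCc1ccccc1
F0 | step 12 | none | none
F2 | step 10 | tert-butyl (5aS,6R)-1-oxo-6-(propan-2-yl)-9-[(trifluoromethanesulfonyl)oxy]-1,3,5a,6,7,8-hexahydro-2-benzoxepine-4-carboxylate (enol triflate) | CC(C)[C@H]1CCC(OS(=O)(=O)C(F)(F)F)=C2C(=O)OCC(C(=O)OC(C)(C)C)=C[C@H]12
F3 | step 10 | tert-butyl (5aS,6R)-1-oxo-6-(propan-2-yl)-9-[(trimethylsilyl)methyl]-1,3,5a,6,7,8-hexahydro-2-benzoxepine-4-carboxylate (allylsilane) | CC(C)[C@H]1CCC(C[Si](C)(C)C)=C2C(=O)OCC(C(=O)OC(C)(C)C)=C[C@H]12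
F4 | step 18 | tert-butyl (5aR,6S)-1-oxo-6-(propan-2-yl)-9-[(trifluoromethanesulfonyl)oxy]-1,3,5a,6,7,8-hexahydro-2-benzoxepine-4-carboxylate (enol triflate) | CC(C)[C@@H]1CCC(OS(=O)(=O)C(F)(F)F)=C2C(=O)OCC(C(=O)OC(C)(C)C)=C[C@@H]12
F5 | step 18 | tert-butyl (5aR,6S)-1-oxo-6-(propan-2-yl)-9-[(trimethylsilyl)methyl]-1,3,5a,6,7,8-hexahydro-2-benzoxepine-4-carboxylate (allylsilane) | CC(C)[C@@H]1CCC(C[Si](C)(C)C)=C2C(=O)OCC(C(=O)OC(C)(C)C)=C[C@@H]12
F6 | step 9 | methyl (1S,2S,3R)-2-[(1E)-3-tert-butoxy-2-(hydroxymethyl)-3-oxoprop-1-en-1-yl]-6-oxo-3-(propan-2-yl)cyclohexane-1-carboxylate (hydroxy enoate) | CC(C)[C@H]1CCC(=O)[C@@H](C(=O)OC)[C@@H]1/C=C(\CO)C(=O)OC(C)(C)C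
F7 | step 17 | methyl (1R,2R,3S)-2-[(1E)-3-tert-butoxy-2-(hydroxymethyl)-3-oxoprop-1-en-1-yl]-6-oxo-3-(propan-2-yl)cyclohexane-1-carboxylate (hydroxy enoate) | CC(C)[C@@H]1CCC(=O)[C@H](C(=O)OC)[C@H]1/C=C(\CO)C(=O)OC(C)(C)C
F0 | step 19 | none | none
F0 | step 22 | none | none
F8 | step 20 | spiro-epoxide of 28 (oxirane spanning C4' and C13', configuration of 28 retained) | CC(C)[C@@H]1CC[C@]3(CO3)[C@@H]2C(=O)OCC(C(=O)OC(C)(C)C)=C[C@@H]12
A1 | alternative 1 | bicyclic lactone, allyl ester and acetonide | CC(C)[C@H]1CC[C@@]3(COC(C)(C)O3)[C@H]2C(=O)OCC(C(=O)OCC=C)=C[C@H]12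
A2 | alternative 1 | trans aldehyde acid (C7 aldehyde, C11 acid, C4/C13 acetonide) | CC(C)[C@H]1CC[C@@]2(COC(C)(C)O2)[C@@H](C(=O)O)[C@@H]1C=O
A3 | alternative 1 | allyl 2-(diethoxyphosphoryl)acrylate | C=C(C(=O)OCC=C)P(=O)(OCC)OCC
A4 | alternative 2 | nitro cyclohexene carbaldehyde | O=CC1=C[C@H](COCc2ccc(OC)cc2)[C@@H](C(C)C)[C@H]([N+](=O)[O-])C1
A5 | alternative 2 | 3-(4-methoxybenzyloxy)propanal | O=CCCOCc1ccc(OC)cc1
A6 | alternative 2 | (E)-3-methyl-1-nitrobut-1-ene | CC(C)/C=C/[N+](=O)[O-]
A7 | alternative 2 | acrolein | C=CC=O
A8 | alternative 3 | protected dimer (acetonide, allyl ester) | CC(C)[C@H]1CC[C@@]5(COC(C)(C)O5)[C@H]2C(=O)OCC(C(=O)OC[C@@]3(O)CC[C@@H](C(C)C)[C@@H]4C=C(C(=O)OCC=C)COC(=O)[C@H]43)=C[C@H]12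
A9 | alternative 3 | iodo-oxepinone (acetonide) | CC(C)[C@H]1CC[C@@]3(COC(C)(C)O3)[C@H]2C(=O)OCC(I)=C[C@H]12
A10 | alternative 3 | antipodal diol, allyl ester | OC[C@@]3(O)CC[C@@H](C(C)C)[C@@H]4C=C(C(=O)OCC=C)COC(=O)[C@H]43
A11 | alternative 3 | carbon monoxide | [C-]#[O+]
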